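**Plan**

1. Retrosynthesis: take off the four methoxymethyl (MOM) ethers and lower C4 to the alcohol level; then cut ring C at O1–C8a and at C3–C4 in one step; last, cut C6–geranyl and C4a–CHO on ring A.
2. Forward: ring A is dressed first from symmetric 5-fluororesorcinol bis-MOM ether by two directed lithiations (geranyl between the oxygens, then CHO next to fluorine). Ring B arrives as an (R)-chlorohydrin. Ring C is closed last by a [3+3] union of the two halves.
3. Key event: the β-oxido alkyllithium from the chlorohydrin adds through C3 to the aldehyde carbon C4, and the alkoxide O1 then displaces fluoride at C8a (SNAr).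
4. Enabling feature: ring A is a phloroglucinol, so C8a carries oxygen in the target, sits ortho to the carbon bearing C4 and meta to the C5 and C7 oxygens. Offered as C–F it is inductively activated by both meta alkoxy groups, and O1/C3 (a 1,2-O,C-dianion on C2) match C8a/C4 (a 1,3-dielectrophile across C4a).
5. Stereochemistry: C2 is set by asymmetric transfer hydrogenation (catalyst control) and no bond to it is touched afterwards. C4 stays an alcohol while base is present, so C2 cannot be scrambled; the E-olefin comes from geranyl bromide.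

Key step: step 7

Remark: 5-fluororesorcinol (1) is taken as a purchasable arene; if needed it is one ether cleavage away from 1-fluoro-3,5-dimethoxybenzene. "Geranyl" means (2E)-3,7-dimethylocta-2,6-dien-1-yl.

**Route**

Step 1
Reactants: 1 5-fluorobenzene-1,3-diol
Product: 2 1-fluoro-3,5-bis(methoxymethoxy)benzene
Conditions: MOMCl, i-Pr2NEt, CH2Cl2, 0 °C to rt
Reagents that add atoms: chloromethyl methyl ether, COCCl
Why: Williamson-type O-alkylation of both phenols should give the bis-acetal, which is stable to base and serves as the directing group for both lithiations.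

Step 2
Reactants: 2 1-fluoro-3,5-bis(methoxymethoxy)benzene; 3 geranyl bromide
Product: 5 2-geranyl-5-fluoro-1,3-bis(methoxymethoxy)benzene, via aryllithium 4 (not isolated)
Conditions: n-BuLi, Et2O, 0 °C; CuBr·SMe2 (10 mol %), then 3, −40 °C to rt
Reagents that add atoms: n-butyllithium, CCCC[Li] (lithium of 4 only)
Why: Directed ortho-metalation with n-BuLi in ether and no amine additive is coordination-controlled and should occur at the one position flanked by two chelating OMOM groups; copper-catalysed SN2 allylation of the aryllithium then places the chain on the future C6 with the E-olefin kept, and the symmetric arene allows no positional isomer.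

Step 3
Reactants: 5 2-geranyl-5-fluoro-1,3-bis(methoxymethoxy)benzene
Product: 8 6-fluoro-3-geranyl-2,4-bis(methoxymethoxy)benzaldehyde, via aryllithium 6 (not isolated), via hemiaminal alkoxide 7 (not isolated)
Conditions: n-BuLi, TMEDA, THF, −78 °C; DMF, −78 to 0 °C; H2O
Reagents that add atoms: N,N-dimethylformamide, CN(C)C=O; n-butyllithium, CCCC[Li] (lithium of 6 and 7 only)
Why: Second directed ortho-metalation: the two remaining ring hydrogens of 5 are equivalent and each lies between fluorine and an OMOM group, so lithiation at −78 °C (below the temperature at which LiF is lost) and formylation with DMF should give a single aldehyde.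

Step 4
Reactants: 9 1-(3,5-dihydroxyphenyl)ethanone
Product: 10 1-[3,5-bis(methoxymethoxy)phenyl]ethanone
Conditions: MOMCl, i-Pr2NEt, CH2Cl2, 0 °C to rt
Reagents that add atoms: chloromethyl methyl ether, COCCl
Why: Williamson-type O-alkylation protects both ring B phenols as base-stable acetals that come off together with those of ring A at the end.

Step 5
Reactants: 10 1-[3,5-bis(methoxymethoxy)phenyl]ethanone
Product: 12 1-[3,5-bis(methoxymethoxy)phenyl]-2-chloroethanone, via silyl enol ether 11 (not isolated)
Conditions: LiN(SiMe3)2, Me3SiCl, THF, −78 to 0 °C; then NCS, 0 °C to rt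
Reagents that add atoms: N-chlorosuccinimide, O=C1CCC(=O)N1Cl; chlorotrimethylsilane, C[Si](C)(C)Cl (silyl group of 11 only)
Why: Electrophilic α-chlorination of the silyl enol ether is regiospecific for the methyl carbon and keeps chlorine off the electron-rich ring.

Step 6
Reactants: 12 1-[3,5-bis(methoxymethoxy)phenyl]-2-chloroethanone
Product: 13 (1R)-1-[3,5-bis(methoxymethoxy)phenyl]-2-chloroethanol
Conditions: RuCl[(S,S)-TsDPEN](p-cymene) (1 mol %), HCO2H/Et3N azeotrope, EtOAc, rt
Reagents that add atoms: none
Why: Noyori asymmetric transfer hydrogenation: the (S,S)-TsDPEN ruthenium hydride should attack the ketone face that gives (S)-1-arylethanols from aryl methyl ketones, which here is the (R)-chlorohydrin because CH2Cl outranks aryl, and the acidic formate medium prevents closure to the epoxide.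

Step 7
Reactants: 13 (1R)-1-[3,5-bis(methoxymethoxy)phenyl]-2-chloroethanol; 8 6-fluoro-3-geranyl-2,4-bis(methoxymethoxy)benzaldehyde
Product: 16 (2S)-2-[3,5-bis(methoxymethoxy)phenyl]-6-geranyl-5,7-bis(methoxymethoxy)chroman-4-ol (both C4 epimers), via β-oxido alkyllithium 14 (not isolated), via dilithium diolate 15 (not isolated)
Conditions: n-BuLi (1 equiv), THF, −78 °C; lithium naphthalenide LiC10H8 (2 equiv), −78 °C; 8, −78 °C; then KOt-Bu (1 equiv), DMPU, −78 to 60 °C; H2O
Reagents that add atoms: n-butyllithium, CCCC[Li], lithium naphthalenide, [Li+].[CH-]1C=C[CH]c2ccccc12 (lithium of 14 and 15 only)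
Why: After O-lithiation of 13, two equivalents of lithium naphthalenide exchange chlorine for lithium at −78 °C to give the β-oxido alkyllithium 14, whose carbanion carbon (C3 of the target) adds to the aldehyde carbon (C4) of 8 to give diolate 15; on warming with KOt-Bu and DMPU the ring B carbinol oxygen (O1) adds to the fluorine-bearing carbon C8a and fluoride leaves through a Meisenheimer anion. The closest known reaction types are the carbonyl addition of β-oxido organolithiums made from chlorohydrins by reductive lithiation and the intramolecular SNAr etherification of aryl fluorides that gives chromans. Ring C closes by 6-exo-trig attack of O1 on C8a, the four-membered alternative from the C4 alkoxide being out of reach. C2 is not a new stereocentre: it is the carbinol carbon of 13, none of its bonds is made or broken because its oxygen acts as the nucleophile, so the configuration from step 6 is kept, while the new C4 carbinol forms without control and is erased in step 8. The step needs carbonyl addition to outrun β-elimination of the alkyllithium (secured by working at −78 °C with a fast aldehyde electrophile) and needs an electrophilic C8a without a conjugating acceptor, which the two meta alkoxy groups at C5 and C7 (inductive pull, no resonance donation to C8a) and the single fluorine provide. Because C4 is an alkoxide and not a ketone while base is present, neither retro-aldol cleavage nor E1cB opening of ring C can scramble C2.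

Step 8
Reactants: 16 (2S)-2-[3,5-bis(methoxymethoxy)phenyl]-6-geranyl-5,7-bis(methoxymethoxy)chroman-4-ol
Product: 17 (2S)-2-[3,5-bis(methoxymethoxy)phenyl]-6-geranyl-5,7-bis(methoxymethoxy)chroman-4-one
Conditions: Dess–Martin periodinane, CH2Cl2, 0 °C to rt
Reagents that add atoms: none
Why: Dess–Martin oxidation of the benzylic secondary alcohol should bring both C4 epimers to one ketone under near-neutral conditions that leave C2, the geranyl olefins and the acetals untouched.

Step 9
Reactants: 17 (2S)-2-[3,5-bis(methoxymethoxy)phenyl]-6-geranyl-5,7-bis(methoxymethoxy)chroman-4-one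
Product: 18 Schizolaenone C
Conditions: HCl (2 M aq), MeOH/THF, 40 °C
Reagents that add atoms: none
Why: Acid-catalysed acetal solvolysis (transacetalisation to dimethoxymethane) should free all four phenols, and acidic conditions at mild temperature avoid the base-induced retro-oxa-Michael pathway that would racemise C2.

**Compound list**

1 | 5-fluorobenzene-1,3-diol (5-fluororesorcinol) | Oc1cc(O)cc(F)c1 | starting material
2 | 1-fluoro-3,5-bis(methoxymethoxy)benzene | COCOc1cc(F)cc(OCOC)c1 | intermediate
3 | geranyl bromide, (2E)-1-bromo-3,7-dimethylocta-2,6-diene | CC(C)=CCC/C(C)=C/CBr | starting material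
4 | [4-fluoro-2,6-bis(methoxymethoxy)phenyl]lithium (not isolated) | [Li]c1c(OCOC)cc(F)cc1OCOC | intermediate
5 | 2-[(2E)-3,7-dimethylocta-2,6-dien-1-yl]-5-fluoro-1,3-bis(methoxymethoxy)benzene | CC(C)=CCC/C(C)=C/Cc1c(OCOC)cc(F)cc1OCOC | intermediate
6 | {3-[(2E)-3,7-dimethylocta-2,6-dien-1-yl]-6-fluoro-2,4-bis(methoxymethoxy)phenyl}lithium (not isolated) | CC(C)=CCC/C(C)=C/Cc1c(OCOC)cc(F)c([Li])c1OCOC | intermediate
7 | lithium (dimethylamino){3-[(2E)-3,7-dimethylocta-2,6-dien-1-yl]-6-fluoro-2,4-bis(methoxymethoxy)phenyl}methanolate (not isolated) | CC(C)=CCC/C(C)=C/Cc1c(OCOC)cc(F)c(C(O[Li])N(C)C)c1OCOC | intermediate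
8 | 3-[(2E)-3,7-dimethylocta-2,6-dien-1-yl]-6-fluoro-2,4-bis(methoxymethoxy)benzaldehyde | CC(C)=CCC/C(C)=C/Cc1c(OCOC)cc(F)c(C=O)c1OCOC | intermediate
9 | 1-(3,5-dihydroxyphenyl)ethanone | CC(=O)c1cc(O)cc(O)c1 | starting material
10 | 1-[3,5-bis(methoxymethoxy)phenyl]ethanone | CC(=O)c1cc(OCOC)cc(OCOC)c1 | intermediate
11 | ({1-[3,5-bis(methoxymethoxy)phenyl]ethenyl}oxy)(trimethyl)silane (not isolated) | C=C(O[Si](C)(C)C)c1cc(OCOC)cc(OCOC)c1 | intermediate
12 | 1-[3,5-bis(methoxymethoxy)phenyl]-2-chloroethanone | O=C(CCl)c1cc(OCOC)cc(OCOC)c1 | intermediate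
13 | (1R)-1-[3,5-bis(methoxymethoxy)phenyl]-2-chloroethanol | ClC[C@H](O)c1cc(OCOC)cc(OCOC)c1 | intermediate
14 | lithium (1S)-1-[3,5-bis(methoxymethoxy)phenyl]-2-lithioethanolate (not isolated; same spatial arrangement as 13, the descriptor changes because CH2Li ranks below aryl) | [Li]C[C@H](O[Li])c1cc(OCOC)cc(OCOC)c1 | intermediate
15 | dilithium (3S)-3-[3,5-bis(methoxymethoxy)phenyl]-1-{3-[(2E)-3,7-dimethylocta-2,6-dien-1-yl]-6-fluoro-2,4-bis(methoxymethoxy)phenyl}propane-1,3-diolate, both C1 epimers (not isolated) | CC(C)=CCC/C(C)=C/Cc1c(OCOC)cc(F)c(C(O[Li])C[C@H](O[Li])c2cc(OCOC)cc(OCOC)c2)c1OCOC | intermediate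
16 | (2S)-2-[3,5-bis(methoxymethoxy)phenyl]-6-[(2E)-3,7-dimethylocta-2,6-dien-1-yl]-5,7-bis(methoxymethoxy)-3,4-dihydro-2H-chromen-4-ol, both C4 epimers | CC(C)=CCC/C(C)=C/Cc1c(OCOC)cc2c(c1OCOC)C(O)C[C@@H](c1cc(OCOC)cc(OCOC)c1)O2 | intermediate
17 | (2S)-2-[3,5-bis(methoxymethoxy)phenyl]-6-[(2E)-3,7-dimethylocta-2,6-dien-1-yl]-5,7-bis(methoxymethoxy)-2,3-dihydro-4H-chromen-4-one | CC(C)=CCC/C(C)=C/Cc1c(OCOC)cc2c(c1OCOC)C(=O)C[C@@H](c1cc(OCOC)cc(OCOC)c1)O2 | intermediate
18 | Schizolaenone C, (2S)-2-(3,5-dihydroxyphenyl)-6-[(2E)-3,7-dimethylocta-2,6-dien-1-yl]-5,7-dihydroxy-2,3-dihydro-4H-chromen-4-one | CC(C)=CCC/C(C)=C/Cc1c(O)cc2c(c1O)C(=O)C[C@@H](c1cc(O)cc(O)c1)O2 | target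

**Count and risks**

Total steps: 9. Longest linear sequence: 6 (steps 1, 2, 3, 7, 8, 9; the ring B branch 4, 5, 6, 7, 8, 9 is equally long).

Steps most likely to fail:

Step 7. The β-oxido alkyllithium may be lost by β-elimination of lithium oxide or by proton abstraction before it adds to the hindered aldehyde, and the Meisenheimer addition of the alkoxide to an arene without a conjugating acceptor may be slow. The fallback sets out from 8 and 10 and comes back at 16. The lithium enolate of 10 (LiN(i-Pr)2, THF, −78 °C) is added to 8 in a crossed aldol addition, which makes the same C3–C4 bond and gives racemic 1-[3,5-bis(methoxymethoxy)phenyl]-3-{3-geranyl-6-fluoro-2,4-bis(methoxymethoxy)phenyl}-3-hydroxypropan-1-one F1. Asymmetric transfer hydrogenation of its aryl ketone with RuCl[(S,S)-TsDPEN](p-cymene) and HCO2H/Et3N should set the ring B carbinol and give (1S)-1-[3,5-bis(methoxymethoxy)phenyl]-3-{3-geranyl-6-fluoro-2,4-bis(methoxymethoxy)phenyl}propane-1,3-diol F2 as a mixture of epimers at the other carbinol. The isolated diol is then closed to 16 by SNAr with KOt-Bu (2 equiv) in THF/DMPU at 60 °C, free of organolithium residues.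

Step 2. Metalation ortho to fluorine (acidity control) may compete with metalation between the two acetal oxygens (coordination control), and the wrong aryllithium would then lose LiF to an aryne. The fallback sets out from 1 and comes back at 5. Free 5-fluororesorcinol is C-allylated with geraniol on acidic Al2O3 (1,2-dichloroethane, reflux), a surface-templated ortho-allylation of phenols that favours the position flanked by both hydroxyls, to give 2-geranyl-5-fluorobenzene-1,3-diol F3. Protection with MOMCl and i-Pr2NEt then gives 5.

Step 9. The freed C5 or C7 hydroxyl may add to the proximal geranyl olefin under acid, the chain may undergo cation–olefin cyclisation, and acid-catalysed opening and reclosure of ring C would erode the configuration at C2. The fallback sets out from 17 and comes back at 18. Instead of protic solvolysis, the methoxymethyl groups are transferred to a thiol under aprotic Lewis-acid activation (ZnBr2, n-PrSH, CH2Cl2, 0 °C), a fast cleavage without a strong Brønsted acid. No compound outside the list is made on this way (F0).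

**Further compounds**

F1 | step 7 | 1-[3,5-bis(methoxymethoxy)phenyl]-3-{3-[(2E)-3,7-dimethylocta-2,6-dien-1-yl]-6-fluoro-2,4-bis(methoxymethoxy)phenyl}-3-hydroxypropan-1-one (racemic) | CC(C)=CCC/C(C)=C/Cc1c(OCOC)cc(F)c(C(O)CC(=O)c2cc(OCOC)cc(OCOC)c2)c1OCOC
F2 | step 7 | (1S)-1-[3,5-bis(methoxymethoxy)phenyl]-3-{3-[(2E)-3,7-dimethylocta-2,6-dien-1-yl]-6-fluoro-2,4-bis(methoxymethoxy)phenyl}propane-1,3-diol (both C3 epimers) | CC(C)=CCC/C(C)=C/Cc1c(OCOC)cc(F)c(C(O)C[C@H](O)c2cc(OCOC)cc(OCOC)c2)c1OCOC
F3 | step 2 | 2-[(2E)-3,7-dimethylocta-2,6-dien-1-yl]-5-fluorobenzene-1,3-diol | CC(C)=CCC/C(C)=C/Cc1c(O)cc(F)cc1O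
F0 | step 9 | none | none
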